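What does more starting material buy in c(target) after 40 min, with the gas held at 0.82 mM?

| setting | dusk | summer | alder | cedar | maple | birch | ash |
|---|---|---|---|---|---|---|---|
| starting material | 0.020 M | 0.020 M | 0.020 M | 0.060 M | 0.20 M | 0.50 M | 1.5 M |
| capture agent | 0.67 mM | 2 mM | 1.00 mM | 1.00 mM | 1.00 mM | 1.00 mM | 1.00 mM |
| gas | 0.82 mM (held) | 0.82 mM (held) | 0.82 mM (held) | 0.82 mM (held) | 0.82 mM (held) | 0.82 mM (held) | 0.82 mM (held) |
| remark | run made earlier | run made earlier |  |  |  |  |  |
| time |  |  | 40 min | 40 min | 40 min | 40 min | 40 min |

- dusk (time / min: target / %, starting material / %): 2.50: 24.1, 58.0; 5.00: 41.9, 29.9; 8.00: 55.5, 11.4; 10.0: 59.8, 4.7; 12.0: 62.6, 2.0; 15.0: 63.5, 1.0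
- summer (time / min: target / %, starting material / %): 1.00: 9.6, 83.1; 2.00: 18.7, 66.0; 3.00: 27.7, 51.7; 5.00: 41.3, 29.6; 8.00: 54.9, 10.4; 15.0: 63.2, 1.1

(scatter of a reading: 0.5 percentage points)

- [target] at the end for alder, cedar, maple, birch, ash, in this order
- how the row runs (rises all the way / falls all the way / hardly changes / rises, then falls / falls, then rises)

- at the start none of the gas is in solution
- "hardly changes" means that all values lie within two and a half points (for a concentration: within two and a half percent of the largest)

I start from the early readings. The dusk flask makes target at 1.93 mM min⁻¹ over its first 2.50 min, and the summer flask at 1.85 mM min⁻¹ over its first 3.00 min, although the capture agent goes from 0.67 mM to 2 mM. So I carry their mean, the target pace, meaning the target made per minute while starting material is plentiful: 1.89 mM min⁻¹. I take it to be zero-order in starting material, paid for by the gas. I take the rest of the starting material to leave by a drain proportional to what is there. From the summer readings, counting what is neither target nor starting material against the mean amount present, I read 0.0905 min⁻¹.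

The balance of starting material is then pace plus drain. It lasts for the natural logarithm of (one plus starting drain over pace), divided by that drain constant, and target is pace times that time, stopped at 40 min.

A second way is the share of the charge (selectivity) that dusk ended with, 63.5%. For alder the share gives 12.7 mM and the pace gives 14.0 mM, so the two lie 1.30 mM apart, and both draw on the dusk readings. For ash they part: the share gives 952 mM, but that asks for 23.8 mM min⁻¹, far above the pace read, so the share is the one that cheats. By my reckoning the starting material of ash lasts 47.4 min, longer than the run, so I stop its tally at 75.5 mM.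

My row for cedar, maple, birch and ash is 28.3 mM, 49.2 mM, 67.1 mM, 75.5 mM, rising at each step.

The forecast gives 0.0128 M, 0.03 M, 0.055 M, 0.022 M, 0.008 M, which rises, then falls, on the ground that “the gas-starved solution has poor selectivity”. After maple it falls while mine rises: at ash it stands at 0.008 M against my 75.5 mM.

The flasks give 0.0131 M, 0.0306 M, 0.0607 M, 0.0822 M, 0.0924 M: the row rises all the way.

    starting material + partner → target (k = 6.60 M⁻¹ s⁻¹)
    starting material → side product (k = 0.00140 s⁻¹)
    starting material → intermediate A (k = 1.70 × 10⁻⁴ s⁻¹)
    partner + intermediate A → intermediate B (k = 4.60 M⁻¹ s⁻¹)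
    intermediate B → intermediate C (k = 0.00110 s⁻¹)
    intermediate C → target (k = 0.00100 s⁻¹)
    capture agent + intermediate A → trapped intermediate (k = 0.00460 M⁻¹ s⁻¹)
    gas ⇌ partner, rate k8*(csat - [partner]) (kL = 0.0670 s⁻¹)

The pace gave ash 75.5 mM against 0.0924 M, and cedar 28.3 mM against 0.0306 M. In ash, target gained 2.31 mM min⁻¹ on average, less than the 3.30 mM min⁻¹ at which gas crosses into a solution free of partner, while side product gained 31.1 mM min⁻¹. At 40.0 min ash held 82.9% of its charge as side product, with partner at 7.82 × 10⁻⁵ M.

The numbers in the tables were computed with made-up constants; the scatter is artificial.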